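**Plan**

- The last cuts are the four benzyl ethers and the benzylic CH2–C(=O) bond of the 4-hydroxy-2-oxopentyl chain (C-acylation of a tert-butyl arylacetate, then loss of CO2), which leaves a homophthalate.
- The homophthalate is cut at two neighbouring ring bonds of ring B, C1–C(=O)O and C6–CH2. The carboxyl carbon on C1 and the CH2–carbonyl carbon on C6 sit side by side, with the C2 oxygen flanking C1; this is the pattern left when 3,5-bis(benzyloxy)benzyne inserts into the CH2–C(=O) bond of a malonate.
- The malonate, the hydroxybutyrate ester and the aryl–CH2 bond of the 1-arylpropan-2-ol are cut last.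
- Forward, no ring is closed. The chain is joined in the order arylpropanol, hydroxybutyrate, tert-butyl malonate, aryne insertion (ring B arrives whole), acyl side chain, unmasking.
- All three (R) centres are bought: (R)-propylene oxide gives the arylpropanyl carbinol, and methyl (R)-3-hydroxybutanoate is used twice (middle ester and terminal carbinol). No step breaks a bond at these carbons.

Key step: step 10

Assumption: 1-bromo-3,5-bis(benzyloxy)benzene is taken as purchasable (otherwise one benzylation from 5-bromoresorcinol). Ring A is the resorcinol ring of the arylpropanyl unit; ring B is the benzoate ring.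

**Route**

Step 1
Reactants: 1 methyl (R)-3-hydroxybutanoate
Product: 2 methyl (R)-3-[(tert-butyldimethylsilyl)oxy]butanoate
Conditions: TBSCl, imidazole, DMF, 0 °C → rt
Reagents that add atoms: tert-butyldimethylsilyl chloride, CC(C)(C)[Si](C)(C)Cl
Why: Imidazole-promoted silylation of a secondary alcohol is routine and leaves the stereocentre untouched.

Step 2
Reactants: 2 methyl (R)-3-[(tert-butyldimethylsilyl)oxy]butanoate
Product: 3 (R)-3-[(tert-butyldimethylsilyl)oxy]butanoic acid
Conditions: LiOH·H2O, THF/MeOH/H2O, 0 °C → rt; then cold 1 M HCl to pH 3–4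
Reagents that add atoms: lithium hydroxide, [Li+].[OH-]
Why: Saponification of the methyl ester at low temperature should proceed without β-elimination, and the brief, mildly acidic work-up keeps the silyl ether.

Step 3
Reactants: 4 1-bromo-3,5-bis(benzyloxy)benzene; 5 (R)-propylene oxide
Product: 7 (R)-1-[3,5-bis(benzyloxy)phenyl]propan-2-ol, via arylmagnesium bromide 6 (not isolated)
Conditions: Mg, THF, 50 °C; then CuI (10 mol %), 5, −30 → 0 °C; aq. NH4Cl
Reagents that add atoms: none
Why: Copper-catalysed epoxide opening by an aryl Grignard reagent occurs at the unsubstituted carbon, so the C–O stereocentre of the epoxide is carried unchanged into the (R)-carbinol.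

Step 4
Reactants: 7 (R)-1-[3,5-bis(benzyloxy)phenyl]propan-2-ol; 3 (R)-3-[(tert-butyldimethylsilyl)oxy]butanoic acid
Product: 8 (R)-1-[3,5-bis(benzyloxy)phenyl]propan-2-yl (R)-3-[(tert-butyldimethylsilyl)oxy]butanoate
Conditions: DCC, DMAP (cat.), CH2Cl2, 0 °C → rt
Reagents that add atoms: none
Why: Steglich esterification of an unhindered acid with a secondary alcohol breaks only the O–H bond of the carbinol, so both centres are retained.

Step 5
Reactants: 8 (R)-1-[3,5-bis(benzyloxy)phenyl]propan-2-yl (R)-3-[(tert-butyldimethylsilyl)oxy]butanoate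
Product: 9 (R)-1-[3,5-bis(benzyloxy)phenyl]propan-2-yl (R)-3-hydroxybutanoate
Conditions: HF·pyridine, THF/pyridine, 0 °C → rt
Reagents that add atoms: none
Why: Buffered HF cleaves the silyl ether without the basic medium in which a β-oxygenated ester could eliminate, and it spares esters and benzyl ethers.

Step 6
Reactants: 9 (R)-1-[3,5-bis(benzyloxy)phenyl]propan-2-yl (R)-3-hydroxybutanoate; 10 mono-tert-butyl malonate
Product: 11 tert-butyl (R)-4-{[(R)-1-[3,5-bis(benzyloxy)phenyl]propan-2-yl]oxy}-4-oxobutan-2-yl malonate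
Conditions: DCC, DMAP (cat.), CH2Cl2, 0 °C
Reagents that add atoms: none
Why: Carbodiimide coupling of a malonic half-ester (Steglich esterification) acylates the secondary hydroxyl at 0 °C with retention, since no bond to the stereocentre is broken.

Step 7
Reactants: 12 3,5-bis(benzyloxy)phenol
Product: 13 2-bromo-3,5-bis(benzyloxy)phenol
Conditions: NBS (1.0 equiv), CH2Cl2, −78 °C
Reagents that add atoms: N-bromosuccinimide, O=C1CCC(=O)N1Br
Why: Electrophilic aromatic bromination of the trioxygenated ring should take place ortho to the free hydroxyl, the less crowded of the two activated positions, and one equivalent at low temperature limits dibromination.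

Step 8
Reactants: 13 2-bromo-3,5-bis(benzyloxy)phenol
Product: 14 [2-bromo-3,5-bis(benzyloxy)phenoxy]trimethylsilane
Conditions: HN(SiMe3)2, THF, 70 °C; evaporate
Reagents that add atoms: hexamethyldisilazane, C[Si](C)(C)N[Si](C)(C)C
Why: O-silylation of a phenol by hexamethyldisilazane releases only ammonia and gives the silyl ether needed for the silyl shift of the next step.

Step 9
Reactants: 14 [2-bromo-3,5-bis(benzyloxy)phenoxy]trimethylsilane
Product: 17 3,5-bis(benzyloxy)-2-(trimethylsilyl)phenyl trifluoromethanesulfonate, via aryllithium 15 (not isolated), via lithium phenoxide 16 (not isolated)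
Conditions: n-BuLi, THF, −100 → −80 °C; then Tf2O, −100 → −80 °C
Reagents that add atoms: trifluoromethanesulfonic anhydride, FC(F)(F)S(=O)(=O)OS(=O)(=O)C(F)(F)F
Why: Bromine–lithium exchange is followed by an O-to-C silyl shift (retro-Brook rearrangement) to the ortho-silyl phenoxide, which the anhydride traps as the triflate; this is the standard entry to ortho-silylaryl triflates.

Step 10
Reactants: 17 3,5-bis(benzyloxy)-2-(trimethylsilyl)phenyl trifluoromethanesulfonate; 11 tert-butyl (R)-4-{[(R)-1-[3,5-bis(benzyloxy)phenyl]propan-2-yl]oxy}-4-oxobutan-2-yl malonate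
Product: 19 (R)-4-{[(R)-1-[3,5-bis(benzyloxy)phenyl]propan-2-yl]oxy}-4-oxobutan-2-yl 2,4-bis(benzyloxy)-6-(2-tert-butoxy-2-oxoethyl)benzoate, via benzyne 18 (not isolated)
Conditions: 17 (1.4 equiv), KF, 18-crown-6, THF, 0 °C → rt
Reagents that add atoms: none
Why: Fluoride removes the silyl group of 17 and triflate leaves to give benzyne 18; the potassium enolate of malonate 11 then adds to the aryne carbon remote from the flanking benzyloxy group (future C6), which places the aryl anion on the carbon beside that oxygen (future C1), where it is inductively stabilised. This anion adds to the less shielded ester carbonyl in a 4-exo-trig closure to a transient benzocyclobutenoxide, whose fragmentation breaks the former malonate CH2–C(=O) bond and leaves the whole hydroxybutyrate ester on C1 and the tert-butyl acetate enolate on C6, which further malonate protonates. The closest known reaction type is the fluoride-triggered insertion of arynes into the C–C bond of malonates and β-keto esters (aryne acyl-alkylation); the four-membered ring is not retained. No stereocentre is formed and the two existing ones lie outside the reacting atoms. Two selectivities are needed: the orientation on the aryne, secured by the benzyloxy group beside the triple bond, and transfer of the secondary alkyl ester in preference to the tert-butyl ester, secured by the bulk around the tert-butyl ester carbonyl. The malonate CH2 is the only site acidic enough for fluoride at room temperature, which protects the β-acyloxy ester from elimination.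

Step 11
Reactants: 3 (R)-3-[(tert-butyldimethylsilyl)oxy]butanoic acid
Product: 20 (R)-3-[(tert-butyldimethylsilyl)oxy]butanoyl chloride
Conditions: 1-chloro-N,N,2-trimethylprop-1-en-1-amine, CH2Cl2, 0 °C → rt; used crude
Reagents that add atoms: 1-chloro-N,N,2-trimethylprop-1-en-1-amine, CC(C)=C(Cl)N(C)C
Why: The α-chloroenamine converts a carboxylic acid into its chloride under neutral conditions without free HCl, so the silyl ether should survive.

Step 12
Reactants: 19 (R)-4-{[(R)-1-[3,5-bis(benzyloxy)phenyl]propan-2-yl]oxy}-4-oxobutan-2-yl 2,4-bis(benzyloxy)-6-(2-tert-butoxy-2-oxoethyl)benzoate; 20 (R)-3-[(tert-butyldimethylsilyl)oxy]butanoyl chloride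
Product: 21 (R)-4-{[(R)-1-[3,5-bis(benzyloxy)phenyl]propan-2-yl]oxy}-4-oxobutan-2-yl 2,4-bis(benzyloxy)-6-[(5R)-1-tert-butoxy-5-[(tert-butyldimethylsilyl)oxy]-1,3-dioxohexan-2-yl]benzoate (both epimers at the benzylic carbon)
Conditions: LiN(SiMe3)2 (2.05 equiv), THF, −78 °C; then 20 (1.2 equiv), −78 °C; AcOH quench at −78 °C
Reagents that add atoms: none
Why: In this Claisen-type C-acylation of a lithium ester enolate, the benzylic CH2 between the tert-butyl ester and the ester-bearing arene is the most acidic site by several pKa units and the second equivalent of base is taken up by the more acidic β-keto ester product; the new benzylic stereocentre is of no consequence because the next step removes it.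

Step 13
Reactants: 21 (R)-4-{[(R)-1-[3,5-bis(benzyloxy)phenyl]propan-2-yl]oxy}-4-oxobutan-2-yl 2,4-bis(benzyloxy)-6-[(5R)-1-tert-butoxy-5-[(tert-butyldimethylsilyl)oxy]-1,3-dioxohexan-2-yl]benzoate
Product: 24 (R)-4-{[(R)-1-[3,5-bis(benzyloxy)phenyl]propan-2-yl]oxy}-4-oxobutan-2-yl 2,4-bis(benzyloxy)-6-[(R)-4-hydroxy-2-oxopentyl]benzoate, via keto acid 22 (not isolated), via silyl ether ketone 23 (not isolated)
Conditions: TFA/CH2Cl2 (1:3), anisole (co-solvent), H2O (5 equiv), 0 °C → rt; aq. NaHCO3 work-up
Reagents that add atoms: none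
Why: Acidolysis of the tert-butyl ester should give a β-keto acid that decarboxylates at room temperature, and wet TFA also cleaves the secondary silyl ether, while anisole intercepts the tert-butyl cation and the aryl benzyl ethers and both remaining esters tolerate the short exposure.

Step 14
Reactants: 24 (R)-4-{[(R)-1-[3,5-bis(benzyloxy)phenyl]propan-2-yl]oxy}-4-oxobutan-2-yl 2,4-bis(benzyloxy)-6-[(R)-4-hydroxy-2-oxopentyl]benzoate
Product: 25 Hansforester K
Conditions: H2 (1 atm), Pd/C (10% Pd on carbon), EtOAc/MeOH, rt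
Reagents that add atoms: none
Why: Hydrogenolysis of the four aryl benzyl ethers over Pd/C at ambient pressure should leave the ketone, the esters and the three carbinol centres unchanged.

**Compound list**

1 | methyl (R)-3-hydroxybutanoate | C[C@@H](O)CC(=O)OC | starting material
2 | methyl (R)-3-[(tert-butyldimethylsilyl)oxy]butanoate | C[C@@H](O[Si](C)(C)C(C)(C)C)CC(=O)OC | intermediate
3 | (R)-3-[(tert-butyldimethylsilyl)oxy]butanoic acid | C[C@@H](O[Si](C)(C)C(C)(C)C)CC(=O)O | intermediate
4 | 1-bromo-3,5-bis(benzyloxy)benzene | Brc1cc(OCc2ccccc2)cc(OCc2ccccc2)c1 | starting material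
5 | (R)-propylene oxide | C[C@@H]1CO1 | starting material
6 | [3,5-bis(benzyloxy)phenyl]magnesium bromide (formed in the flask) | Br[Mg]c1cc(OCc2ccccc2)cc(OCc2ccccc2)c1 | intermediate
7 | (R)-1-[3,5-bis(benzyloxy)phenyl]propan-2-ol | C[C@H](Cc1cc(OCc2ccccc2)cc(OCc2ccccc2)c1)O | intermediate
8 | (R)-1-[3,5-bis(benzyloxy)phenyl]propan-2-yl (R)-3-[(tert-butyldimethylsilyl)oxy]butanoate | C[C@H](Cc1cc(OCc2ccccc2)cc(OCc2ccccc2)c1)OC(=O)C[C@@H](C)O[Si](C)(C)C(C)(C)C | intermediate
9 | (R)-1-[3,5-bis(benzyloxy)phenyl]propan-2-yl (R)-3-hydroxybutanoate | C[C@H](Cc1cc(OCc2ccccc2)cc(OCc2ccccc2)c1)OC(=O)C[C@@H](C)O | intermediate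
10 | mono-tert-butyl malonate (3-tert-butoxy-3-oxopropanoic acid) | CC(C)(C)OC(=O)CC(=O)O | starting material
11 | tert-butyl (R)-4-{[(R)-1-[3,5-bis(benzyloxy)phenyl]propan-2-yl]oxy}-4-oxobutan-2-yl malonate | C[C@H](Cc1cc(OCc2ccccc2)cc(OCc2ccccc2)c1)OC(=O)C[C@@H](C)OC(=O)CC(=O)OC(C)(C)C | intermediate
12 | 3,5-bis(benzyloxy)phenol | Oc1cc(OCc2ccccc2)cc(OCc2ccccc2)c1 | starting material
13 | 2-bromo-3,5-bis(benzyloxy)phenol | Oc1cc(OCc2ccccc2)cc(OCc2ccccc2)c1Br | intermediate
14 | [2-bromo-3,5-bis(benzyloxy)phenoxy]trimethylsilane | C[Si](C)(C)Oc1cc(OCc2ccccc2)cc(OCc2ccccc2)c1Br | intermediate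
15 | [2,4-bis(benzyloxy)-6-(trimethylsilyloxy)phenyl]lithium (formed in the flask) | C[Si](C)(C)Oc1cc(OCc2ccccc2)cc(OCc2ccccc2)c1[Li] | intermediate
16 | lithium 3,5-bis(benzyloxy)-2-(trimethylsilyl)phenoxide (formed in the flask) | [Li+].[O-]c1cc(OCc2ccccc2)cc(OCc2ccccc2)c1[Si](C)(C)C | intermediate
17 | 3,5-bis(benzyloxy)-2-(trimethylsilyl)phenyl trifluoromethanesulfonate | C[Si](C)(C)c1c(OS(=O)(=O)C(F)(F)F)cc(OCc2ccccc2)cc1OCc1ccccc1 | intermediate
18 | 3,5-bis(benzyloxy)benzyne (formed in the flask) | C1#CC(OCc2ccccc2)=CC(OCc2ccccc2)=C1 | intermediate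
19 | (R)-4-{[(R)-1-[3,5-bis(benzyloxy)phenyl]propan-2-yl]oxy}-4-oxobutan-2-yl 2,4-bis(benzyloxy)-6-(2-tert-butoxy-2-oxoethyl)benzoate | C[C@H](Cc1cc(OCc2ccccc2)cc(OCc2ccccc2)c1)OC(=O)C[C@@H](C)OC(=O)c1c(OCc2ccccc2)cc(OCc2ccccc2)cc1CC(=O)OC(C)(C)C | intermediate
20 | (R)-3-[(tert-butyldimethylsilyl)oxy]butanoyl chloride | C[C@@H](O[Si](C)(C)C(C)(C)C)CC(=O)Cl | intermediate
21 | β-keto ester: 19 carrying the (R)-3-[(tert-butyldimethylsilyl)oxy]butanoyl group on its benzylic carbon, both epimers at that carbon | C[C@H](Cc1cc(OCc2ccccc2)cc(OCc2ccccc2)c1)OC(=O)C[C@@H](C)OC(=O)c1c(OCc2ccccc2)cc(OCc2ccccc2)cc1C(C(=O)OC(C)(C)C)C(=O)C[C@@H](C)O[Si](C)(C)C(C)(C)C | intermediate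
22 | keto acid: free carboxylic acid corresponding to tert-butyl ester 21 (formed in the flask) | C[C@H](Cc1cc(OCc2ccccc2)cc(OCc2ccccc2)c1)OC(=O)C[C@@H](C)OC(=O)c1c(OCc2ccccc2)cc(OCc2ccccc2)cc1C(C(=O)O)C(=O)C[C@@H](C)O[Si](C)(C)C(C)(C)C | intermediate
23 | (R)-4-{[(R)-1-[3,5-bis(benzyloxy)phenyl]propan-2-yl]oxy}-4-oxobutan-2-yl 2,4-bis(benzyloxy)-6-[(R)-4-[(tert-butyldimethylsilyl)oxy]-2-oxopentyl]benzoate (formed in the flask) | C[C@H](Cc1cc(OCc2ccccc2)cc(OCc2ccccc2)c1)OC(=O)C[C@@H](C)OC(=O)c1c(OCc2ccccc2)cc(OCc2ccccc2)cc1CC(=O)C[C@@H](C)O[Si](C)(C)C(C)(C)C | intermediate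
24 | (R)-4-{[(R)-1-[3,5-bis(benzyloxy)phenyl]propan-2-yl]oxy}-4-oxobutan-2-yl 2,4-bis(benzyloxy)-6-[(R)-4-hydroxy-2-oxopentyl]benzoate | C[C@H](Cc1cc(OCc2ccccc2)cc(OCc2ccccc2)c1)OC(=O)C[C@@H](C)OC(=O)c1c(OCc2ccccc2)cc(OCc2ccccc2)cc1CC(=O)C[C@@H](C)O | intermediate
25 | Hansforester K, (R)-1-(3,5-dihydroxyphenyl)propan-2-yl (R)-3-{[2,4-dihydroxy-6-[(R)-4-hydroxy-2-oxopentyl]benzoyl]oxy}butanoate | C[C@H](Cc1cc(O)cc(O)c1)OC(=O)C[C@@H](C)OC(=O)c1c(O)cc(O)cc1CC(=O)C[C@@H](C)O | target

**Step count**

Total: 14 steps. Longest linear sequence: 9 steps (1, 2, 4, 5, 6, 10, 12, 13, 14).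

**Steps most likely to fail**

Step 10. The aryl anion may be protonated before it closes onto a carbonyl, which would give plain C-arylation of the malonate. It may also close onto the tert-butyl ester and so transfer the wrong carboxyl group, or fluoride may induce β-elimination of the malonate from the butanoate. The fallback gives up the aryne and attaches the two carbon substituents of ring B by classical arene chemistry, setting out from bromide 4 and alcohol 9 and returning at 19. Palladium-catalysed coupling of 4 with the commercial Reformatsky reagent BrZnCH2CO2tBu (Pd(dba)2, P(tBu)3, THF; Negishi-type coupling) would give tert-butyl 2-[3,5-bis(benzyloxy)phenyl]acetate F1. Vilsmeier–Haack formylation (POCl3, DMF) is expected ortho to the side chain and para to a benzyloxy group, giving tert-butyl 2-[3,5-bis(benzyloxy)-2-formylphenyl]acetate F2. Pinnick oxidation (NaClO2, NaH2PO4, 2-methyl-2-butene) would give 2,4-bis(benzyloxy)-6-(2-tert-butoxy-2-oxoethyl)benzoic acid F3. The neutral chloroenamine of step 11 would convert this into 2,4-bis(benzyloxy)-6-(2-tert-butoxy-2-oxoethyl)benzoyl chloride F4, which acylates alcohol 9 (Et3N, DMAP, CH2Cl2, rt → 40 °C) with retention to give 19. This esterification of a doubly ortho-substituted acid is slower than the aryne transfer, which is why it is held in reserve.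

Step 12. The second equivalent of amide base may deprotonate the CH2 next to the butanoate carbonyl, after which the ring B carboxylate is lost by β-elimination. With less base, proton transfer from product to enolate stalls the conversion. The product enolate could also close onto the neighbouring benzoate. The fallback uses a single equivalent of base and a neutral acylation, setting out from 19 and returning at 21. Enolisation with LiN(SiMe3)2 (1.0 equiv) and trapping with Me3SiCl at −78 °C would give the O-trimethylsilyl ketene acetal of 19 F5. This reacts with acid chloride 20 in CH2Cl2 (rt, optionally catalytic ZnBr2) by C-acylation of the ketene silyl acetal, giving 21 with no basic species present once the carbon–carbon bond has formed.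

Step 13. The tert-butyl cation may alkylate the benzyloxy-substituted rings (Friedel–Crafts), benzyl groups may be lost or migrate in acid, the β-hydroxy ketone may dehydrate, or the silyl ether may be cleaved only in part. The fallback separates the three events and avoids protic acid, setting out from 21 and returning at 24. Me3SiOTf with 2,6-lutidine in CH2Cl2 at 0 °C cleaves the tert-butyl ester by silyl transfer, with the tert-butyl group leaving as isobutene in a base-buffered medium, to give the trimethylsilyl ester of keto acid 22 F6. Aqueous methanol work-up hydrolyses it (and any enol silyl ether) to keto acid 22, which loses CO2 on gentle warming to silyl ether ketone 23, isolated in this variant. HF·pyridine under the conditions of step 5 then removes the silyl ether to give 24.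

**Further compounds**

F1 | step 10 | tert-butyl 2-[3,5-bis(benzyloxy)phenyl]acetate | CC(C)(C)OC(=O)Cc1cc(OCc2ccccc2)cc(OCc2ccccc2)c1
F2 | step 10 | tert-butyl 2-[3,5-bis(benzyloxy)-2-formylphenyl]acetate | CC(C)(C)OC(=O)Cc1cc(OCc2ccccc2)cc(OCc2ccccc2)c1C=O
F3 | step 10 | 2,4-bis(benzyloxy)-6-(2-tert-butoxy-2-oxoethyl)benzoic acid | CC(C)(C)OC(=O)Cc1cc(OCc2ccccc2)cc(OCc2ccccc2)c1C(=O)O
F4 | step 10 | 2,4-bis(benzyloxy)-6-(2-tert-butoxy-2-oxoethyl)benzoyl chloride | CC(C)(C)OC(=O)Cc1cc(OCc2ccccc2)cc(OCc2ccccc2)c1C(=O)Cl
F5 | step 12 | O-trimethylsilyl ketene acetal of 19 (E/Z mixture) | C[C@H](Cc1cc(OCc2ccccc2)cc(OCc2ccccc2)c1)OC(=O)C[C@@H](C)OC(=O)c1c(OCc2ccccc2)cc(OCc2ccccc2)cc1C=C(O[Si](C)(C)C)OC(C)(C)C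
F6 | step 13 | trimethylsilyl ester of keto acid 22 (both epimers at the benzylic carbon) | C[C@H](Cc1cc(OCc2ccccc2)cc(OCc2ccccc2)c1)OC(=O)C[C@@H](C)OC(=O)c1c(OCc2ccccc2)cc(OCc2ccccc2)cc1C(C(=O)O[Si](C)(C)C)C(=O)C[C@@H](C)O[Si](C)(C)C(C)(C)C
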